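**Easy step.** Pre-initiator turns into initiator with a half-life of 0.692 min, and initiator, with free monomer as charged, meets it with a half-life of 0.380 min. Both are far shorter than the run, so we count one chain begun per pre-initiator charged.

    free monomer + initiator → living end + monomer in chains (k1 = 0.608 M⁻¹ s⁻¹)
    free monomer + living end → monomer in chains + living end, rate k2*[living end]*[free monomer] (k2 = 10.6 M⁻¹ s⁻¹)
    monomer in chains + living end → free monomer + living end, rate k3*[living end] as long as [monomer in chains] is above zero (k3 = 0.0561 s⁻¹)
    pre-initiator → initiator (k4 = 0.0167 s⁻¹)

| setting | dusk | noon |
|---|---|---|
| free monomer | 0.050 M | 0.050 M |
| pre-initiator | 0.25 mM | 1.0 mM |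
| time | 1.5 h | 1.5 h |

1. which of the two ends with the longer chains by the average number of monomer units in a chain (chains begun, living or dead) ("neither" if they lie within 10%) (dusk / noon / neither)
2. average number of monomer units in a chain (chains begun, living or dead) at the end, dusk
3. average number of monomer units in a chain (chains begun, living or dead) at the end, noon

- the average divides the monomer in chains by the number of chains begun, living and dead together
- run time (dusk): 1.5 h

**Late end.** Each living end adds free monomer at 10.6 M⁻¹ s⁻¹ times c(free monomer) and hands monomer back at 0.0561 s⁻¹. The net flow therefore stops at the ceiling concentration, the rate constant of handing back over that of adding, 5.29 mM; the trade calls it the equilibrium monomer concentration. The concentration of living ends cancels out of it. Joining the two ends, we take the length as the charge of free monomer minus the ceiling, divided by the charge of pre-initiator.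

**Turning pre-initiator.** By hand, dusk gives 179 and noon 44.7. The charge at noon is larger by a factor of 4.00, the ceiling stays put, and the noon chains come out shorter by that same factor.

**Turning free monomer.** By hand, free monomer counts towards length above the ceiling, so a charge of 0.050 M should keep 10.6% free in either flask.

**Turning time.** Near the ceiling the approach is pseudo-first-order, with a half-life of ln(2) over the rate constant of adding times c(living end). That is 4.36 min at dusk and 1.09 min at noon. The run is much longer than the dusk value, so by hand more time adds nothing.

**The result.** The forecast said dusk, with 178.8 against 44.7, since “the dusk chains are four times longer”. The flasks give 179 at dusk and 44.7 at noon, so dusk has the longer chains. Dusk already stands at 124 after 0.150 h, and after 15.0 h, ten times the run, it reads 179.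

**Charge counts.** Dusk and noon end with 10.6% and 10.6% of their charged monomer still free. The gap in length is due to the pre-initiator charge: noon given the dusk charge reads 179 instead of 44.7. The ceiling carries over to a neighbour, the noon flask charged with 0.020 M of free monomer instead. By hand its length is 14.7; the flask reads 14.7, with 26% of its charge still free.

The constants used here were set for the occasion; no experiment stands behind them.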